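**Plan**
Numbering: ten-membered ring C1 (bears the exocyclic CH2), C2=C3 (cis), C4 (CH–CMe2OH), C5, C6, C7 (O–C–CH3), C9 (fusion CH), C10, C11; C8 is the benzylic CH(isobutyl) of the pyran ring.
Feature: the benzopyran holds the chain aryl–C8–C9–C7–O, a phenol bonded through an ortho carbon to C8 and through its oxygen to C7 of the methyl enone unit C8=C9–C7(=O)CH3; aryl–C8 and O–C7 are cut together to 3,5-dimethoxyphenol and an α-allyl enone.
Other cuts, in retrosynthetic order: the two O–CH3 bonds, C2=C3 with the C1 methylene (enyne/ring-closing metathesis), the two aryl–CHO bonds, C3–C4 (vinyl opening of a C4 epoxide), C4–C5 (alkenyl–alkyl coupling), C6–C7 (ketene acetal onto the C7 oxocarbenium ion), C1–C2 (alkyne from the allyl group).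
Forward: pyran ring first (step 2), then the C7 quaternary centre, the chains on C7 and C9, the formyl groups, the ten-membered ring (step 17) and the free phenols.
Stereochemistry: C8 from the chiral primary amine; C9 and C7 from C8 (proton, then carbon nucleophile, both anti to the pseudoaxial isobutyl group); C4 from Shi epoxidation and SN2 inversion; the cis C2=C3 alkene from the ring size.

Key step: step 2

Assumption: the quinine-derived 9-amino-9-deoxy-epi-cinchona amine is taken to give the 8R adduct (4R in chroman numbering); if the sense is the opposite, the quinidine-derived pseudoenantiomer is used and nothing else changes.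

**Step 1**
Reactants: 1 3-methylbutanal; 2 hex-5-en-2-one
Product: 3 (E)-3-allyl-6-methylhept-3-en-2-one
Conditions: Amberlyst 15, neat 2 (3 equiv), slow addition of 1, 60 °C; distillation
Reagents that add atoms: none
Why: Acid-catalysed crossed aldol condensation, in which the ketone reacts through its more substituted enol so that the C=C forms at the internal methylene, and the conjugated trisubstituted enone settles as the E isomer.

**Step 2**
Reactants: 3 (E)-3-allyl-6-methylhept-3-en-2-one; 4 3,5-dimethoxyphenol (1.5 equiv)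
Product: 6 (4R)-3-allyl-4-isobutyl-5,7-dimethoxy-2-methylchroman-2-ol (C2/C3 epimers), via open-chain keto-phenol 5 (not isolated)
Conditions: 9-amino-9-deoxy-epi-quinine (20 mol%), TFA (40 mol%), toluene, 40 °C
Reagents that add atoms: none
Why: The amine condenses with 3 to an iminium ion, the phenol, held through its OH by the protonated quinuclidine, adds through an ortho carbon to C8 in a Friedel–Crafts-type conjugate addition, and hydrolysis of the enamine releases ketone 5 and the catalyst. The closest known reaction type is the cinchona primary amine-catalysed Friedel–Crafts alkylation of naphthols and electron-rich phenols with enones that ends in hemiketal formation, here applied to an α-branched enone, a class that such amines already activate toward other nucleophiles. The pyran ring closes by reversible 6-exo-trig addition of the phenol oxygen to the C7 carbonyl, which holds the adduct as the chroman-2-ol. C8 is the only stereocentre the step has to set and it is controlled by the catalyst, which blocks one face of the iminium ion; C9 (enamine protonation) and C7 (anomeric) are left mixed and are erased in step 3. The step needs ortho rather than para C-alkylation and mono- rather than bis-alkylation: the two ortho carbons are equivalent, only ortho attack is assisted by the hydrogen bond to the catalyst and trapped as the hemiketal, and the excess of phenol suppresses a second addition.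

**Step 3**
Reactants: 6 chroman-2-ol
Product: 7 (4R)-3-allyl-4-isobutyl-5,7-dimethoxy-2-methyl-4H-chromene
Conditions: p-TsOH·H2O (5 mol%), 4 Å MS, CH2Cl2, rt
Reagents that add atoms: none
Why: Acid-catalysed dehydration of the hemiketal (E1 through the C7 oxocarbenium ion) should give the more substituted endocyclic enol ether, which removes the C7/C9 mixture and leaves C8 untouched.

**Step 4**
Reactants: 7 4H-chromene
Product: 10 methyl 2-[(2R,3S,4R)-3-allyl-4-isobutyl-5,7-dimethoxy-2-methylchroman-2-yl]acetate, via 2-chloro ether 8 (not isolated), via oxocarbenium chloride 9 (not isolated)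
Conditions: HCl (1.05 equiv, 2 M in Et2O), CH2Cl2, −78 °C; then CH2=C(OMe)OTBS (2.5 equiv), TMSOTf (10 mol%), −78 → −40 °C
Reagents that add atoms: 1-(tert-butyldimethylsilyloxy)-1-methoxyethene, C=C(OC)O[Si](C)(C)C(C)(C)C
Why: Markovnikov hydrochlorination of the enol ether followed by Mukaiyama-type substitution of the tertiary α-chloro ether through oxocarbenium ion 9: the isobutyl group, held pseudoaxial by strain with the peri methoxy group and the C9 chain, shields one face, so the proton enters C9 and then the ketene acetal enters C7 from the opposite face, which sets C9 (S) and C7 (R) with C10 cis and C6 trans to isobutyl.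

**Step 5**
Reactants: 10 chromanyl acetate
Product: 11 2-[(2R,3S,4R)-3-allyl-4-isobutyl-5,7-dimethoxy-2-methylchroman-2-yl]ethanol
Conditions: LiAlH4, THF, 0 °C
Reagents that add atoms: none
Why: Hydride reduction of the ester to the primary alcohol, with no other reducible group present.

**Step 6**
Reactants: 11 primary alcohol
Product: 12 (2R,3S,4R)-3-allyl-2-(2-iodoethyl)-4-isobutyl-5,7-dimethoxy-2-methylchroman
Conditions: PPh3, imidazole, I2, CH2Cl2, 0 °C → rt
Reagents that add atoms: iodine, II
Why: Appel-type iodination, an SN2 displacement of the oxyphosphonium ion at an unhindered primary carbon.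

**Step 7**
Reactants: 12 primary iodide
Product: 13 (2R,3S,4R)-3-allyl-4-isobutyl-5,7-dimethoxy-2-methyl-2-(4-methylpent-3-en-1-yl)chroman
Conditions: (2-methylprop-1-enyl)MgBr (3 equiv), CuI (10 mol%), THF, −20 → 0 °C
Reagents that add atoms: (2-methylprop-1-en-1-yl)magnesium bromide, CC(C)=C[Mg]Br
Why: Copper-catalysed cross-coupling of an alkenyl Grignard reagent with a primary alkyl iodide forms C4–C5 and places the trisubstituted alkene that later carries C4 and the carbinol carbon.

**Step 8**
Reactants: 13 diene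
Product: 15 3-[(2R,3S,4R)-4-isobutyl-5,7-dimethoxy-2-methyl-2-(4-methylpent-3-en-1-yl)chroman-3-yl]propan-1-ol, via B-alkyl-9-BBN 14 (not isolated)
Conditions: 9-BBN (1.3 equiv), THF, 0 °C → rt; then NaOH, H2O2, 0 °C
Reagents that add atoms: hydrogen peroxide, OO
Why: Anti-Markovnikov hydroboration–oxidation with 9-BBN, which reacts far faster with the monosubstituted allyl alkene than with the trisubstituted one.

**Step 9**
Reactants: 15 primary alcohol
Product: 16 3-[(2R,3S,4R)-4-isobutyl-5,7-dimethoxy-2-methyl-2-(4-methylpent-3-en-1-yl)chroman-3-yl]propanal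
Conditions: Dess–Martin periodinane, NaHCO3, CH2Cl2, 0 °C → rt
Reagents that add atoms: none
Why: Dess–Martin oxidation of the primary alcohol to the aldehyde under buffered conditions that spare the alkene and the electron-rich arene.

**Step 10**
Reactants: 16 aldehyde
Product: 17 (2R,3S,4R)-3-(4,4-dibromobut-3-en-1-yl)-4-isobutyl-5,7-dimethoxy-2-methyl-2-(4-methylpent-3-en-1-yl)chroman
Conditions: CBr4 (2 equiv), PPh3 (4 equiv), 2,6-lutidine, CH2Cl2, 0 °C
Reagents that add atoms: carbon tetrabromide, BrC(Br)(Br)Br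
Why: First stage of the Corey–Fuchs reaction, a Wittig-type dibromo-olefination that adds C2.

**Step 11**
Reactants: 17 dibromoalkene
Product: 19 (2R,3S,4R)-4-isobutyl-5,7-dimethoxy-2-methyl-2-(4-methylpent-3-en-1-yl)-3-[4-(triethylsilyl)but-3-yn-1-yl]chroman, via lithium acetylide 18 (not isolated)
Conditions: n-BuLi (2.1 equiv), THF, −78 °C; then Et3SiCl, −78 → 0 °C
Reagents that add atoms: chlorotriethylsilane, CC[Si](Cl)(CC)CC
Why: Second stage of the Corey–Fuchs reaction (Br/Li exchange and Fritsch–Buttenberg–Wiechell rearrangement to the acetylide), trapped on carbon by the silyl chloride so that the alkyne is protected for steps 12 to 15.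

**Step 12**
Reactants: 19 silyl alkyne with trisubstituted alkene
Product: 20 (2R,3S,4R)-2-{2-[(2R)-3,3-dimethyloxiran-2-yl]ethyl}-4-isobutyl-5,7-dimethoxy-2-methyl-3-[4-(triethylsilyl)but-3-yn-1-yl]chroman
Conditions: D-fructose-derived Shi ketone (30 mol%), Oxone, K2CO3, Bu4NHSO4, MeCN–DMM/aq. borate buffer (pH 10.5), 0 °C
Reagents that add atoms: potassium peroxymonosulfate (Oxone), [K+].[O-]S(=O)(=O)OO
Why: Shi asymmetric epoxidation, in which the chiral dioxirane transfers oxygen to the only alkene through the spiro transition state and should set the epoxide carbon C4 as R under reagent control.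

**Step 13**
Reactants: 20 epoxide
Product: 21 (2R,3S,4R)-2-[(3R)-3-ethenyl-4-hydroxy-4-methylpentyl]-4-isobutyl-5,7-dimethoxy-2-methyl-3-[4-(triethylsilyl)but-3-yn-1-yl]chroman
Conditions: CH2=CHMgBr (4 equiv), CuBr·SMe2 (20 mol%), THF, −30 → 0 °C; aq. NH4Cl
Reagents that add atoms: vinylmagnesium bromide, C=C[Mg]Br
Why: Copper-catalysed SN2 opening of the trisubstituted epoxide at its less substituted carbon C4 with inversion, which delivers C3, the tertiary alcohol and C4 in the R configuration of the target.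

**Step 14**
Reactants: 21 vinyl carbinol
Product: 22 (2R,3S,4R)-6,8-dibromo-2-[(3R)-3-ethenyl-4-hydroxy-4-methylpentyl]-4-isobutyl-5,7-dimethoxy-2-methyl-3-[4-(triethylsilyl)but-3-yn-1-yl]chroman
Conditions: NBS (2.05 equiv), MeCN, −20 → 0 °C, dark
Reagents that add atoms: N-bromosuccinimide, O=C1CCC(=O)N1Br
Why: Electrophilic aromatic bromination at the two free ring positions, each flanked by two oxygen substituents and far more nucleophilic than the monosubstituted alkene.

**Step 15**
Reactants: 22 aryl dibromide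
Product: 24 (2R,3S,4R)-2-[(3R)-3-ethenyl-4-hydroxy-4-methylpentyl]-4-isobutyl-5,7-dimethoxy-2-methyl-3-[4-(triethylsilyl)but-3-yn-1-yl]chroman-6,8-dicarbaldehyde, via aryldilithium 23 (not isolated)
Conditions: t-BuLi (5.2 equiv), THF, −78 °C; then DMF (8 equiv), −78 → −20 °C; aq. NH4Cl
Reagents that add atoms: N,N-dimethylformamide, CN(C)C=O
Why: Double bromine–lithium exchange and Bouveault formylation with DMF, with the alcohol carried as its lithium alkoxide and the alkyne C–H masked by silicon.

**Step 16**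
Reactants: 24 silyl alkyne dialdehyde
Product: 25 (2R,3S,4R)-3-(but-3-yn-1-yl)-2-[(3R)-3-ethenyl-4-hydroxy-4-methylpentyl]-4-isobutyl-5,7-dimethoxy-2-methylchroman-6,8-dicarbaldehyde
Conditions: TBAF (1.2 equiv), THF, 0 °C
Reagents that add atoms: none
Why: Fluoride-mediated C-desilylation of the alkynylsilane, which the non-enolisable aryl aldehydes tolerate.

**Step 17**
Reactants: 25 enyne
Product: 27 5,7-di-O-methyl ether of the target (ten-membered ring closed, cis C2=C3, exocyclic C1 methylene), via triene 26 (not isolated)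
Conditions: Grubbs II (15 mol%), ethene (1 atm), toluene (2 mM), rt; then Ar sparge, 80 °C
Reagents that add atoms: ethene, C=C
Why: Enyne cross-metathesis with ethene converts the alkyne into the 2-substituted buta-1,3-diene 26, whose vinyl end then closes onto the C4 vinyl group by ring-closing metathesis, and the ten-membered ring is expected to take the less strained cis C2=C3 geometry.

**Step 18**
Reactants: 27 dimethyl ether
Product: 28 CNP0479784.1 (target)
Conditions: NaSEt (8 equiv), DMF, 90 °C; 1 M HCl work-up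
Reagents that add atoms: none
Why: Nucleophilic O-demethylation (SN2 at methyl by thiolate) of two aryl methyl ethers that are each activated by ortho and para formyl groups, under non-acidic conditions that should spare the diene and the tertiary alcohol.

**Compound list**
1 | 3-methylbutanal | CC(C)CC=O | starting material
2 | hex-5-en-2-one | CC(=O)CCC=C | starting material
3 | (E)-3-allyl-6-methylhept-3-en-2-one | CC(C)C/C=C(\CC=C)C(C)=O | intermediate
4 | 3,5-dimethoxyphenol | COc1cc(O)cc(OC)c1 | starting material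
5 | (4R)-4-(2-hydroxy-4,6-dimethoxyphenyl)-6-methyl-3-(prop-2-en-1-yl)heptan-2-one (C3 epimers) | CC(=O)C(CC=C)[C@@H](CC(C)C)c1c(O)cc(OC)cc1OC | intermediate
6 | (4R)-3-allyl-4-isobutyl-5,7-dimethoxy-2-methylchroman-2-ol (C2/C3 epimers) | C=CCC1[C@@H](CC(C)C)c2c(OC)cc(OC)cc2OC1(C)O | intermediate
7 | (4R)-3-allyl-4-isobutyl-5,7-dimethoxy-2-methyl-4H-chromene | CC1=C(CC=C)[C@@H](CC(C)C)c2c(OC)cc(OC)cc2O1 | intermediate
8 | (3S,4R)-3-allyl-2-chloro-4-isobutyl-5,7-dimethoxy-2-methylchroman (C2 epimers) | CC1(Cl)Oc2cc(OC)cc(OC)c2[C@H](CC(C)C)[C@@H]1CC=C | intermediate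
9 | (3S,4R)-3-allyl-4-isobutyl-5,7-dimethoxy-2-methyl-3,4-dihydrochromenylium chloride | CC1=[O+]c2cc(OC)cc(OC)c2[C@H](CC(C)C)[C@@H]1CC=C.[Cl-] | intermediate
10 | methyl 2-[(2R,3S,4R)-3-allyl-4-isobutyl-5,7-dimethoxy-2-methylchroman-2-yl]acetate | COC(=O)C[C@@]1(C)Oc2cc(OC)cc(OC)c2[C@H](CC(C)C)[C@@H]1CC=C | intermediate
11 | 2-[(2R,3S,4R)-3-allyl-4-isobutyl-5,7-dimethoxy-2-methylchroman-2-yl]ethanol | OCC[C@@]1(C)Oc2cc(OC)cc(OC)c2[C@H](CC(C)C)[C@@H]1CC=C | intermediate
12 | (2R,3S,4R)-3-allyl-2-(2-iodoethyl)-4-isobutyl-5,7-dimethoxy-2-methylchroman | ICC[C@@]1(C)Oc2cc(OC)cc(OC)c2[C@H](CC(C)C)[C@@H]1CC=C | intermediate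
13 | (2R,3S,4R)-3-allyl-4-isobutyl-5,7-dimethoxy-2-methyl-2-(4-methylpent-3-en-1-yl)chroman | CC(C)=CCC[C@@]1(C)Oc2cc(OC)cc(OC)c2[C@H](CC(C)C)[C@@H]1CC=C | intermediate
14 | 9-{3-[(2R,3S,4R)-4-isobutyl-5,7-dimethoxy-2-methyl-2-(4-methylpent-3-en-1-yl)chroman-3-yl]propyl}-9-borabicyclo[3.3.1]nonane | CC(C)=CCC[C@@]1(C)Oc2cc(OC)cc(OC)c2[C@H](CC(C)C)[C@@H]1CCCB1C2CCCC1CCC2 | intermediate
15 | 3-[(2R,3S,4R)-4-isobutyl-5,7-dimethoxy-2-methyl-2-(4-methylpent-3-en-1-yl)chroman-3-yl]propan-1-ol | CC(C)=CCC[C@@]1(C)Oc2cc(OC)cc(OC)c2[C@H](CC(C)C)[C@@H]1CCCO | intermediate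
16 | 3-[(2R,3S,4R)-4-isobutyl-5,7-dimethoxy-2-methyl-2-(4-methylpent-3-en-1-yl)chroman-3-yl]propanal | CC(C)=CCC[C@@]1(C)Oc2cc(OC)cc(OC)c2[C@H](CC(C)C)[C@@H]1CCC=O | intermediate
17 | (2R,3S,4R)-3-(4,4-dibromobut-3-en-1-yl)-4-isobutyl-5,7-dimethoxy-2-methyl-2-(4-methylpent-3-en-1-yl)chroman | CC(C)=CCC[C@@]1(C)Oc2cc(OC)cc(OC)c2[C@H](CC(C)C)[C@@H]1CCC=C(Br)Br | intermediate
18 | {4-[(2R,3S,4R)-4-isobutyl-5,7-dimethoxy-2-methyl-2-(4-methylpent-3-en-1-yl)chroman-3-yl]but-1-yn-1-yl}lithium | CC(C)=CCC[C@@]1(C)Oc2cc(OC)cc(OC)c2[C@H](CC(C)C)[C@@H]1CCC#C[Li] | intermediate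
19 | (2R,3S,4R)-4-isobutyl-5,7-dimethoxy-2-methyl-2-(4-methylpent-3-en-1-yl)-3-[4-(triethylsilyl)but-3-yn-1-yl]chroman | CC(C)=CCC[C@@]1(C)Oc2cc(OC)cc(OC)c2[C@H](CC(C)C)[C@@H]1CCC#C[Si](CC)(CC)CC | intermediate
20 | (2R,3S,4R)-2-{2-[(2R)-3,3-dimethyloxiran-2-yl]ethyl}-4-isobutyl-5,7-dimethoxy-2-methyl-3-[4-(triethylsilyl)but-3-yn-1-yl]chroman | CC1(C)O[C@@H]1CC[C@@]2(C)Oc3cc(OC)cc(OC)c3[C@H](CC(C)C)[C@@H]2CCC#C[Si](CC)(CC)CC | intermediate
21 | (2R,3S,4R)-2-[(3R)-3-ethenyl-4-hydroxy-4-methylpentyl]-4-isobutyl-5,7-dimethoxy-2-methyl-3-[4-(triethylsilyl)but-3-yn-1-yl]chroman | C=C[C@H](C(C)(C)O)CC[C@@]1(C)Oc2cc(OC)cc(OC)c2[C@H](CC(C)C)[C@@H]1CCC#C[Si](CC)(CC)CC | intermediate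
22 | 6,8-dibromo derivative of 21 | C=C[C@H](C(C)(C)O)CC[C@@]1(C)Oc2c(Br)c(OC)c(Br)c(OC)c2[C@H](CC(C)C)[C@@H]1CCC#C[Si](CC)(CC)CC | intermediate
23 | 6,8-dilithio lithium alkoxide derived from 22 | C=C[C@H](C(C)(C)O[Li])CC[C@@]1(C)Oc2c([Li])c(OC)c([Li])c(OC)c2[C@H](CC(C)C)[C@@H]1CCC#C[Si](CC)(CC)CC | intermediate
24 | (2R,3S,4R)-2-[(3R)-3-ethenyl-4-hydroxy-4-methylpentyl]-4-isobutyl-5,7-dimethoxy-2-methyl-3-[4-(triethylsilyl)but-3-yn-1-yl]chroman-6,8-dicarbaldehyde | C=C[C@H](C(C)(C)O)CC[C@@]1(C)Oc2c(C=O)c(OC)c(C=O)c(OC)c2[C@H](CC(C)C)[C@@H]1CCC#C[Si](CC)(CC)CC | intermediate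
25 | (2R,3S,4R)-3-(but-3-yn-1-yl)-2-[(3R)-3-ethenyl-4-hydroxy-4-methylpentyl]-4-isobutyl-5,7-dimethoxy-2-methylchroman-6,8-dicarbaldehyde | C=C[C@H](C(C)(C)O)CC[C@@]1(C)Oc2c(C=O)c(OC)c(C=O)c(OC)c2[C@H](CC(C)C)[C@@H]1CCC#C | intermediate
26 | (2R,3S,4R)-2-[(3R)-3-ethenyl-4-hydroxy-4-methylpentyl]-4-isobutyl-5,7-dimethoxy-2-methyl-3-(3-methylidenepent-4-en-1-yl)chroman-6,8-dicarbaldehyde | C=C[C@H](C(C)(C)O)CC[C@@]1(C)Oc2c(C=O)c(OC)c(C=O)c(OC)c2[C@H](CC(C)C)[C@@H]1CCC(=C)C=C | intermediate
27 | 5,7-di-O-methyl ether of the target (4R,7R,8R,9S; cis C2=C3) | C=C1/C=C\[C@H](C(C)(C)O)CC[C@@]2(C)Oc3c(C=O)c(OC)c(C=O)c(OC)c3[C@H](CC(C)C)[C@@H]2CC1 | intermediate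
28 | CNP0479784.1 (4R,7R,8R,9S; cis C2=C3) | C=C1/C=C\[C@H](C(C)(C)O)CC[C@@]2(C)Oc3c(C=O)c(O)c(C=O)c(O)c3[C@H](CC(C)C)[C@@H]2CC1 | target

**Count and risks**
Total step count: 18. Longest linear sequence: 18 steps (1/2 → 28).

Step 4. What may go wrong: loss of facial control. Protonation of the enol ether may not be fully anti to the isobutyl group, or the oxocarbenium ion may lose H-9 and be re-protonated before capture, so that C9 and with it C7 epimers form; alkylation of the electron-rich arene by the cation is a further drain. Fallback: separate the two events. Setting out from 7, kinetic addition of methanol (MeOH 5 equiv, PPTS 5 mol%, CH2Cl2, −20 °C) should give the mixed methyl ketal (3S,4R)-3-allyl-4-isobutyl-2,5,7-trimethoxy-2-methylchroman F3. This is a neutral compound in which the C9 configuration can be checked, and a wrong C9 epimer can be removed and returned to 7 with TsOH. Ionisation of pure F3 with TMSOTf (1.1 equiv) in the presence of the same ketene acetal and 2,6-di-tert-butyl-4-methylpyridine at −78 °C (Mukaiyama-type ketal substitution) then comes back to the route at 10; the hindered base keeps the cation from losing the C9 proton.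

Step 17. What may go wrong: intermolecular metathesis (oligomers) may outrun closure of the strained ten-membered ring, the reaction may stall at triene 26, or the ring may close to the trans C2=C3 alkene.

Step 2. What may go wrong: condensation of the amine with the α-branched enone is slow and the iminium ion is twisted, so the addition may stall or proceed with weak facial discrimination at C8, and para C-alkylation may compete. Fallback: leave asymmetric catalysis and resolve. Setting out from 3 and 4, a Brønsted acid-catalysed Friedel–Crafts addition with hemiketal closure (p-TsOH 10 mol%, toluene, 60 °C) gives the racemic hemiketal F1, which loses water in the same flask to the racemic 4H-chromene F2. Preparative chromatography on a chiral stationary phase then gives the 4R enantiomer, and the route is rejoined at 7.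

**Further compounds**
F1 | step 2 | rac-3-allyl-4-isobutyl-5,7-dimethoxy-2-methylchroman-2-ol | C=CCC1C(CC(C)C)c2c(OC)cc(OC)cc2OC1(C)O
F2 | step 2 | rac-3-allyl-4-isobutyl-5,7-dimethoxy-2-methyl-4H-chromene | CC1=C(CC=C)C(CC(C)C)c2c(OC)cc(OC)cc2O1
F3 | step 4 | (3S,4R)-3-allyl-4-isobutyl-2,5,7-trimethoxy-2-methylchroman | COC1(C)Oc2cc(OC)cc(OC)c2[C@H](CC(C)C)[C@@H]1CC=C
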